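**Retrosynthetic overview**

1. Target ⇐ removal of three silyl ethers ⇐ γ-lactone closed last by palladium-catalysed cyclocarbonylation of a trans-2-ethynyl alcohol (C-6–O–C-12).
2. C-8 ester ⇐ Mitsunobu C–O coupling with inversion between an axial C-8 alcohol and (Z)-2-(silyloxymethyl)but-2-enoic acid; this is the key bond, it sets C-8 and joins the two fragments.
3. C-6 (as C–B, later C–O with retention) and the C-7 alkyne ⇐ new copper-catalysed borylative alkynylation of a cyclohexenone; enone ⇐ allylic oxidation.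
4. C-5 ⇐ anti-SN2′ substitution of a CBS-derived allylic phosphate; C-10 ⇐ TADDOL-catalysed Diels–Alder reaction of an aminosiloxy diene with 2-(silyloxymethyl)acrolein.
5. Ring order: cyclohexane first (Diels–Alder), α-methylene-γ-lactone last (carbonylation).

Labels: carbons are named as in elemanolides (C-10 quaternary carbon, C-5 carbon bearing the hydroxypropenyl group, C-6 lactone carbinol, C-7, C-8 ester carbinol, C-9 CH2, C-14 the CH2O on C-10, C-11/C-12/C-13 lactone α-carbon/carbonyl/methylene); α = face of the C-10 vinyl group, β = face of the C-10 CH2O group; TBS = tert-butyldimethylsilyl; Bpin = 4,4,5,5-tetramethyl-1,3,2-dioxaborolan-2-yl.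

The TADDOL is defined as the enantiomer that, with this dienophile, gives the C-10 configuration drawn.

**Route**

Step 1
Reactants: 1 3-(TBS-oxy)propanal
Product: 2 2-(TBS-oxymethyl)prop-2-enal
Conditions: 37% aq. CH2O, pyrrolidine (10 mol %), EtCO2H (10 mol %), i-PrOH, 45 °C
Reagents that add atoms: formaldehyde, C=O
Why: Amine-catalysed Mannich condensation–elimination (α-methylenation of an aldehyde) is general for unbranched aldehydes and creates no stereocentre.

Step 2
Reactants: 2 2-(TBS-oxymethyl)prop-2-enal; 3 (E)-3-(TBS-oxy)-N,N-dimethylbuta-1,3-dien-1-amine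
Product: 4 4-(TBS-oxy)-1-(TBS-oxymethyl)-2-(dimethylamino)cyclohex-3-ene-1-carbaldehyde (endo adduct; CHO cis to NMe2; quaternary carbon = future C-10)
Conditions: α,α,α′,α′-tetra(1-naphthyl)-2,2-dimethyl-1,3-dioxolane-4,5-dimethanol (1-naphthyl-TADDOL, 20 mol %, enantiomer giving 4), toluene, −78 °C; used crude
Reagents that add atoms: none
Why: Hydrogen-bond-catalysed Diels–Alder reaction of an aminosiloxy diene with an α-substituted acrolein, in which the amino-bearing terminus bonds to the formyl-bearing carbon and the TADDOL hydroxyl binds the aldehyde and shields one face, so the quaternary centre C-10 is set (the endo amino centre is removed in step 3).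

Step 3
Reactants: 4 Diels–Alder adduct
Product: 6 (4R)-4-(TBS-oxymethyl)-4-ethenylcyclohex-2-en-1-one, via vinyl cycloadduct 5 (not isolated)
Conditions: Ph3PCH3Br, KN(SiMe3)2, THF, 0 °C; then 0.1 M aq. HCl, THF, 0 °C
Reagents that add atoms: methyltriphenylphosphonium bromide, [Br-].C[P+](c1ccccc1)(c1ccccc1)c1ccccc1
Why: Wittig methylenation of the non-enolisable aldehyde is followed by acid hydrolysis of the silyl enol ether and E1cB loss of dimethylamine, which unveils the enone without touching C-10.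

Step 4
Reactants: 6 (4R)-4-(TBS-oxymethyl)-4-ethenylcyclohex-2-en-1-one
Product: 7 (1S,4R)-4-(TBS-oxymethyl)-4-ethenylcyclohex-2-en-1-ol (OH α, cis to the vinyl group)
Conditions: (R)-1-methyl-3,3-diphenyltetrahydro-1H,3H-pyrrolo[1,2-c][1,3,2]oxazaborole ((R)-Me-CBS, 20 mol %), catecholborane, toluene, −78 °C
Reagents that add atoms: none
Why: Corey–Bakshi–Shibata reduction with catecholborane gives catalyst-controlled 1,2-reduction of the enone (the alkene arm acts as the large group), setting the C-7 carbinol on the α face while leaving the alkenes untouched.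

Step 5
Reactants: 8 2-bromoprop-2-en-1-ol
Product: 9 [(2-bromoprop-2-en-1-yl)oxy](tert-butyl)dimethylsilane
Conditions: TBSCl, imidazole, CH2Cl2, 0 °C to rt
Reagents that add atoms: tert-butyldimethylsilyl chloride, CC(C)(C)[Si](C)(C)Cl
Why: Standard silylation of a primary allylic alcohol; no stereocentre is involved.

Step 6
Reactants: 7 (1S,4R)-allylic alcohol; 9 2-bromoallyl TBS ether
Product: 13 3-[3-(TBS-oxy)prop-1-en-2-yl]-4-(TBS-oxymethyl)-4-ethenylcyclohex-1-ene (propenyl group at C-5 β; cis to CH2OTBS), via allylic phosphate 10 (not isolated), via alkenyllithium 11 (not isolated), via alkenylmagnesium bromide 12 (not isolated)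
Conditions: 7: n-BuLi then ClP(O)(OEt)2, THF, −78 to 0 °C; 9: t-BuLi (2 equiv), Et2O, −78 °C, then MgBr2·OEt2; mix, CuBr·SMe2 (10 mol %), THF, −78 to −20 °C
Reagents that add atoms: none
Why: Copper-catalysed anti-SN2′ allylic substitution of an allylic phosphate by an alkenyl Grignard reagent, in which the nucleophile enters at C-5 on the face opposite to the α C-7 leaving group, so the C-7 configuration is transferred to C-5 (new substituent β) and the alkene moves to C-6/C-7.

Step 7
Reactants: 13 diene from step 6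
Product: 15 4-[3-(TBS-oxy)prop-1-en-2-yl]-5-(TBS-oxymethyl)-5-ethenylcyclohex-2-en-1-one (C-8 ketone; C-6/C-7 alkene), via C-8 allylic alcohol 14 (not isolated)
Conditions: SeO2 (20 mol %), t-BuOOH, CH2Cl2, rt; then Dess–Martin periodinane, CH2Cl2, rt
Reagents that add atoms: selenium dioxide, O=[Se]=O; tert-butyl hydroperoxide, CC(C)(C)OO
Why: Selenium dioxide allylic oxidation (ene reaction then [2,3]-shift) prefers the ring CH2 at C-8 over the tertiary doubly allylic C-5–H and over the inductively deactivated silyloxymethyl group, and Dess–Martin oxidation of both C-8 epimers converges on the enone, so no stereocentre is at stake.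

Step 8
Reactants: 15 enone from step 7
Product: 17 3-Bpin-2-[(trimethylsilyl)ethynyl]-4-[3-(TBS-oxy)prop-1-en-2-yl]-5-(TBS-oxymethyl)-5-ethenylcyclohexan-1-one (C-6 Bpin α; C-7 alkynyl β), via boron enolate 16 (not isolated)
Conditions: B2pin2, CuCl (5 mol %), Xantphos [4,5-bis(diphenylphosphino)-9,9-dimethylxanthene] (5 mol %), NaOt-Bu (10 mol %), THF, 0 °C; then KOt-Bu, TMS-EBX, −78 to −40 °C
Reagents that add atoms: bis(pinacolato)diboron, CC1(C)OB(OC1(C)C)B1OC(C)(C)C(C)(C)O1; 1-[(trimethylsilyl)ethynyl]-1,2-benziodoxol-3(1H)-one (TMS-EBX), C[Si](C)(C)C#CI1OC(=O)c2ccccc12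
Why: Proposed new method: a copper–boryl species adds Bpin to C-6 of the enone anti to the C-5 substituent and, with no proton source present, is turned over by B2pin2 to the regiodefined O-boron enolate 16; tert-butoxide then frees the enolate, whose α-carbon attacks the alkyne of the trivalent-iodine reagent (addition, loss of 2-iodobenzoate, 1,2-shift) anti to the new C–B bond, so C-6 (α) and C-7 (β) are set trans in one flask; the closest known reactions are copper-catalysed β-borylation of enones with aldol trapping of the enolate and the α-alkynylation of stabilised enolates (β-keto esters) by ethynylbenziodoxolones.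

Step 9
Reactants: 17 borylated alkynyl ketone
Product: 19 3-Bpin-2-ethynyl-4-[3-(TBS-oxy)prop-1-en-2-yl]-5-(TBS-oxymethyl)-5-ethenylcyclohexan-1-ol (C-8 OH β; axial), via silylalkynyl alcohol 18 (not isolated)
Conditions: LiBH(s-Bu)3, THF, −78 °C; then K2CO3 (cat.), MeOH, 0 °C
Reagents that add atoms: none
Why: Bulky-hydride 1,2-reduction in which LiBH(s-Bu)3 attacks the C-8 ketone from the α face (the β face is blocked by the axial C-10 CH2OTBS group) to give the axial β alcohol, followed by mild methanolytic protodesilylation of the alkyne.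

Step 10
Reactants: 20 ethyl but-2-ynoate
Product: 22 ethyl (Z)-2-(hydroxymethyl)but-2-enoate, via alumino enoate 21 (not isolated)
Conditions: i-Bu2AlH, HMPA, THF, 0 °C; then (CH2O)n, 0 °C to rt; aqueous work-up
Reagents that add atoms: formaldehyde (from paraformaldehyde), C=O
Why: Syn-hydroalumination of the ynoate (hydride to C-3, aluminium to C-2) followed by hydroxymethylation of the vinylalane with retention (vinylalumination) fixes the Z geometry, with the methyl group cis to the ester.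

Step 11
Reactants: 22 ethyl (Z)-2-(hydroxymethyl)but-2-enoate
Product: 23 ethyl (Z)-2-(TBS-oxymethyl)but-2-enoate
Conditions: TBSCl, imidazole, CH2Cl2, rt
Reagents that add atoms: tert-butyldimethylsilyl chloride, CC(C)(C)[Si](C)(C)Cl
Why: Standard silylation of the primary allylic alcohol; the alkene geometry is not affected.

Step 12
Reactants: 23 ethyl (Z)-2-(TBS-oxymethyl)but-2-enoate
Product: 24 (Z)-2-(TBS-oxymethyl)but-2-enoic acid
Conditions: LiOH, THF/H2O, rt; 1 M HCl to pH 4
Reagents that add atoms: lithium hydroxide, [Li+].[OH-]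
Why: Ester saponification under mild conditions that neither isomerise the trisubstituted alkene nor cleave the primary silyl ether.

Step 13
Reactants: 19 axial C-8 alcohol; 24 (Z)-2-(TBS-oxymethyl)but-2-enoic acid
Product: 25 8α-ester: (Z)-2-(TBS-oxymethyl)but-2-enoate of the C-8 epimer of 19 (C-8 O α; equatorial)
Conditions: PPh3, diisopropyl azodicarboxylate, toluene, 0 °C to rt
Reagents that add atoms: none
Why: Mitsunobu esterification, in which the axial C-8 alcohol is activated as an alkoxyphosphonium ion and displaced by the carboxylate in an SN2 step from the open α face, so the C–O bond is formed with inversion, giving the equatorial 8α ester and joining the acid fragment.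

Step 14
Reactants: 25 8α-ester boronate
Product: 26 C-6 alcohol (C-6 OH α; trans to the C-7 ethynyl group)
Conditions: NaBO3·4H2O, THF/H2O, rt
Reagents that add atoms: sodium perborate tetrahydrate, O.O.O.O.[Na+].[O-]OB=O
Why: Perborate oxidation of the secondary alkyl boronate proceeds by 1,2-migration of carbon from boron to oxygen with retention, unveiling the C-6 α hydroxyl under conditions mild enough for the ester.

Step 15
Reactants: 26 trans-2-ethynyl alcohol
Product: 27 tris-TBS ether of the target (trans-fused α-methylene-γ-lactone)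
Conditions: CO (7 atm), PdCl2 (5 mol %), SnCl2 (5 mol %), PPh3 (10 mol %), MeCN, 75 °C
Reagents that add atoms: carbon monoxide, [C-]#[O+]
Why: Palladium-catalysed cyclocarbonylation of a homopropargylic alcohol, in which the hydroxyl is converted to an alkoxycarbonyl–palladium species that adds across the alkyne intramolecularly, closes the lactone and creates the exocyclic methylene with the trans C-6/C-7 relationship already in place.

Step 16
Reactants: 27 tris-TBS ether of the target
Product: 28 target compound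
Conditions: HF·pyridine, pyridine, THF, 0 °C to rt
Reagents that add atoms: none
Why: Fluoride-mediated cleavage of the three primary silyl ethers under buffered acidic conditions leaves the α-methylene lactone and the enoate ester untouched.

**Compound list**

1 | 3-(TBS-oxy)propanal | O=CCCO[Si](C)(C)C(C)(C)C | starting material
2 | 2-(TBS-oxymethyl)prop-2-enal | C=C(C=O)CO[Si](C)(C)C(C)(C)C | intermediate
3 | (E)-3-(TBS-oxy)-N,N-dimethylbuta-1,3-dien-1-amine (Rawal-type diene) | CN(C)/C=C/C(=C)O[Si](C)(C)C(C)(C)C | starting material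
4 | 4-(TBS-oxy)-1-(TBS-oxymethyl)-2-(dimethylamino)cyclohex-3-ene-1-carbaldehyde, endo adduct (CHO cis to NMe2) | O=C[C@]1(CO[Si](C)(C)C(C)(C)C)CCC(O[Si](C)(C)C(C)(C)C)=C[C@@H]1N(C)C | intermediate
5 | 4-(TBS-oxy)-1-(TBS-oxymethyl)-1-ethenyl-2-(dimethylamino)cyclohex-3-ene (not isolated) | C=C[C@]1(CO[Si](C)(C)C(C)(C)C)CCC(O[Si](C)(C)C(C)(C)C)=C[C@@H]1N(C)C | intermediate
6 | (4R)-4-(TBS-oxymethyl)-4-ethenylcyclohex-2-en-1-one | C=C[C@]1(CO[Si](C)(C)C(C)(C)C)CCC(=O)C=C1 | intermediate
7 | (1S,4R)-4-(TBS-oxymethyl)-4-ethenylcyclohex-2-en-1-ol (OH cis to vinyl) | C=C[C@]1(CO[Si](C)(C)C(C)(C)C)CC[C@H](O)C=C1 | intermediate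
8 | 2-bromoprop-2-en-1-ol | C=C(Br)CO | starting material
9 | [(2-bromoprop-2-en-1-yl)oxy](tert-butyl)dimethylsilane | C=C(Br)CO[Si](C)(C)C(C)(C)C | intermediate
10 | diethyl (1S,4R)-4-(TBS-oxymethyl)-4-ethenylcyclohex-2-en-1-yl phosphate (not isolated) | C=C[C@]1(CO[Si](C)(C)C(C)(C)C)CC[C@H](OP(=O)(OCC)OCC)C=C1 | intermediate
11 | [3-(TBS-oxy)prop-1-en-2-yl]lithium (not isolated) | [Li]C(=C)CO[Si](C)(C)C(C)(C)C | intermediate
12 | [3-(TBS-oxy)prop-1-en-2-yl]magnesium bromide (not isolated) | Br[Mg]C(=C)CO[Si](C)(C)C(C)(C)C | intermediate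
13 | 3-[3-(TBS-oxy)prop-1-en-2-yl]-4-(TBS-oxymethyl)-4-ethenylcyclohex-1-ene; C-5 propenyl β (cis to CH2OTBS, trans to vinyl) | C=C[C@]1(CO[Si](C)(C)C(C)(C)C)CCC=C[C@H]1C(=C)CO[Si](C)(C)C(C)(C)C | intermediate
14 | 4-[3-(TBS-oxy)prop-1-en-2-yl]-5-(TBS-oxymethyl)-5-ethenylcyclohex-2-en-1-ol, mixture of C-8 epimers (not isolated) | C=C[C@]1(CO[Si](C)(C)C(C)(C)C)CC(O)C=C[C@H]1C(=C)CO[Si](C)(C)C(C)(C)C | intermediate
15 | 4-[3-(TBS-oxy)prop-1-en-2-yl]-5-(TBS-oxymethyl)-5-ethenylcyclohex-2-en-1-one (propenyl cis to CH2OTBS) | C=C[C@]1(CO[Si](C)(C)C(C)(C)C)CC(=O)C=C[C@H]1C(=C)CO[Si](C)(C)C(C)(C)C | intermediate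
16 | O-Bpin enolate of the 3-Bpin ketone (C-6 Bpin α; not isolated) | C=C[C@]1(CO[Si](C)(C)C(C)(C)C)CC(OB2OC(C)(C)C(C)(C)O2)=C[C@H](B2OC(C)(C)C(C)(C)O2)[C@H]1C(=C)CO[Si](C)(C)C(C)(C)C | intermediate
17 | 3-Bpin-2-[(trimethylsilyl)ethynyl]-4-[3-(TBS-oxy)prop-1-en-2-yl]-5-(TBS-oxymethyl)-5-ethenylcyclohexan-1-one; C-5 β, C-6 Bpin α, C-7 alkynyl β | C=C[C@]1(CO[Si](C)(C)C(C)(C)C)CC(=O)[C@@H](C#C[Si](C)(C)C)[C@H](B2OC(C)(C)C(C)(C)O2)[C@H]1C(=C)CO[Si](C)(C)C(C)(C)C | intermediate
18 | C-8 β alcohol of 17, alkyne still silylated (not isolated) | C=C[C@]1(CO[Si](C)(C)C(C)(C)C)C[C@@H](O)[C@@H](C#C[Si](C)(C)C)[C@H](B2OC(C)(C)C(C)(C)O2)[C@H]1C(=C)CO[Si](C)(C)C(C)(C)C | intermediate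
19 | 3-Bpin-2-ethynyl-4-[3-(TBS-oxy)prop-1-en-2-yl]-5-(TBS-oxymethyl)-5-ethenylcyclohexan-1-ol; C-8 OH β (axial, cis to CH2OTBS) | C=C[C@]1(CO[Si](C)(C)C(C)(C)C)C[C@@H](O)[C@@H](C#C)[C@H](B2OC(C)(C)C(C)(C)O2)[C@H]1C(=C)CO[Si](C)(C)C(C)(C)C | intermediate
20 | ethyl but-2-ynoate | CC#CC(=O)OCC | starting material
21 | ethyl (E)-2-(diisobutylalumanyl)but-2-enoate (not isolated) | CCOC(=O)/C(=C\C)[Al](CC(C)C)CC(C)C | intermediate
22 | ethyl (Z)-2-(hydroxymethyl)but-2-enoate | CCOC(=O)/C(=C\C)CO | intermediate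
23 | ethyl (Z)-2-(TBS-oxymethyl)but-2-enoate | CCOC(=O)/C(=C\C)CO[Si](C)(C)C(C)(C)C | intermediate
24 | (Z)-2-(TBS-oxymethyl)but-2-enoic acid | OC(=O)/C(=C\C)CO[Si](C)(C)C(C)(C)C | intermediate
25 | 8α-[(Z)-2-(TBS-oxymethyl)but-2-enoyl]oxy boronate (C-8 O α, C-7 ethynyl β, C-6 Bpin α) | C=C[C@]1(CO[Si](C)(C)C(C)(C)C)C[C@H](OC(=O)/C(=C\C)CO[Si](C)(C)C(C)(C)C)[C@@H](C#C)[C@H](B2OC(C)(C)C(C)(C)O2)[C@H]1C(=C)CO[Si](C)(C)C(C)(C)C | intermediate
26 | 6α-hydroxy-7β-ethynyl-8α-acyloxy compound (C-6 OH in place of Bpin) | C=C[C@]1(CO[Si](C)(C)C(C)(C)C)C[C@H](OC(=O)/C(=C\C)CO[Si](C)(C)C(C)(C)C)[C@@H](C#C)[C@H](O)[C@H]1C(=C)CO[Si](C)(C)C(C)(C)C | intermediate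
27 | tris-TBS ether of the target (C-14, C-15 and side-chain hydroxyls silylated) | C=C[C@]1(CO[Si](C)(C)C(C)(C)C)C[C@H](OC(=O)/C(=C\C)CO[Si](C)(C)C(C)(C)C)[C@H]2C(=C)C(=O)O[C@@H]2[C@H]1C(=C)CO[Si](C)(C)C(C)(C)C | intermediate
28 | CNP0338073.1 | C=C[C@]1(CO)C[C@H](OC(=O)/C(=C\C)CO)[C@H]2C(=C)C(=O)O[C@@H]2[C@H]1C(=C)CO | target

**Step count and risks**

Total step count: 16. Longest linear sequence: 12 steps (steps 1, 2, 3, 4, 6, 7, 8, 9, 13, 14, 15, 16).

Steps most likely to fail:

Step 8 (the proposed borylative alkynylation). Risks are double alkynylation, slow turnover to the boron enolate without a proton source, and isomerisation of the α-alkynyl ketone. The fallback uses known chemistry, sets out from 15 and returns at 17. Iodine and pyridine in CH2Cl2 give the 2-iodoenone F1. Sonogashira coupling with ethynyltrimethylsilane (PdCl2(PPh3)2, CuI, i-Pr2NH) gives the 2-alkynyl enone F2. Copper-catalysed conjugate borylation with protonation (B2pin2, CuCl, Xantphos, NaOt-Bu, MeOH) then gives 17 together with its C-7 epimer F3, which is separated, re-equilibrated with 1,8-diazabicyclo[5.4.0]undec-7-ene and recycled.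

Step 6 (anti-SN2′ substitution). Risks are attack at the γ-carbon next to the quaternary centre, cis to the CH2OTBS group, and the stability of the β-silyloxy alkenyl organometallic. The fallback sets out from 6 and returns at 13. Reduction of 6 with the (S)-enantiomer of the CBS catalyst and catecholborane gives the C-7 epimeric alcohol F4. Johnson–Claisen rearrangement (MeC(OEt)3, EtCO2H cat., 140 °C) delivers the acetate chain suprafacially to the β face of C-5 and gives the ester F5. LiN(i-Pr)2 then dimethylmethyleneammonium iodide gives the β-amino ester F6. Methyl iodide gives the ammonium iodide F7, and 1,8-diazabicyclo[5.4.0]undec-7-ene eliminates it to the acrylate F8. i-Bu2AlH gives the allylic alcohol F9, and TBSCl with imidazole gives 13.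

Step 13 (Mitsunobu coupling on a hindered axial alcohol with a weakly acidic enoic acid). Risks are no reaction and E2 elimination. The fallback sets out from 19 and returns at 25. Mitsunobu inversion with the more acidic 4-nitrobenzoic acid (PPh3, diisopropyl azodicarboxylate) gives the inverted 4-nitrobenzoate F10. Methanolysis (K2CO3, MeOH) gives the equatorial 8α alcohol F11. This is acylated with retention by acid 24 under Yamaguchi conditions (2,4,6-trichlorobenzoyl chloride, Et3N, 4-(dimethylamino)pyridine) to give 25.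

**Further compounds**

F1 | step 8 | 2-iodo-4-[3-(TBS-oxy)prop-1-en-2-yl]-5-(TBS-oxymethyl)-5-ethenylcyclohex-2-en-1-one | C=C[C@]1(CO[Si](C)(C)C(C)(C)C)CC(=O)C(I)=C[C@H]1C(=C)CO[Si](C)(C)C(C)(C)C
F2 | step 8 | 2-[(trimethylsilyl)ethynyl]-4-[3-(TBS-oxy)prop-1-en-2-yl]-5-(TBS-oxymethyl)-5-ethenylcyclohex-2-en-1-one | C=C[C@]1(CO[Si](C)(C)C(C)(C)C)CC(=O)C(C#C[Si](C)(C)C)=C[C@H]1C(=C)CO[Si](C)(C)C(C)(C)C
F3 | step 8 | C-7 epimer of 17 (alkynyl α, cis to Bpin) | C=C[C@]1(CO[Si](C)(C)C(C)(C)C)CC(=O)[C@H](C#C[Si](C)(C)C)[C@H](B2OC(C)(C)C(C)(C)O2)[C@H]1C(=C)CO[Si](C)(C)C(C)(C)C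
F4 | step 6 | (1R,4R)-4-(TBS-oxymethyl)-4-ethenylcyclohex-2-en-1-ol (OH β, cis to CH2OTBS) | C=C[C@]1(CO[Si](C)(C)C(C)(C)C)CC[C@@H](O)C=C1
F5 | step 6 | ethyl 2-[6-(TBS-oxymethyl)-6-ethenylcyclohex-2-en-1-yl]acetate (acetate chain at C-5 β) | C=C[C@]1(CO[Si](C)(C)C(C)(C)C)CCC=C[C@H]1CC(=O)OCC
F6 | step 6 | ethyl 3-(dimethylamino)-2-[6-(TBS-oxymethyl)-6-ethenylcyclohex-2-en-1-yl]propanoate (mixture at the ester α-carbon) | C=C[C@]1(CO[Si](C)(C)C(C)(C)C)CCC=C[C@H]1C(CN(C)C)C(=O)OCC
F7 | step 6 | trimethylammonium iodide of F6 | C=C[C@]1(CO[Si](C)(C)C(C)(C)C)CCC=C[C@H]1C(C[N+](C)(C)C)C(=O)OCC.[I-]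
F8 | step 6 | ethyl 2-[6-(TBS-oxymethyl)-6-ethenylcyclohex-2-en-1-yl]prop-2-enoate | C=C[C@]1(CO[Si](C)(C)C(C)(C)C)CCC=C[C@H]1C(=C)C(=O)OCC
F9 | step 6 | 2-[6-(TBS-oxymethyl)-6-ethenylcyclohex-2-en-1-yl]prop-2-en-1-ol | C=C[C@]1(CO[Si](C)(C)C(C)(C)C)CCC=C[C@H]1C(=C)CO
F10 | step 13 | 8α-(4-nitrobenzoate) of the C-8 epimer of 19 | C=C[C@]1(CO[Si](C)(C)C(C)(C)C)C[C@H](OC(=O)c2ccc(cc2)[N+](=O)[O-])[C@@H](C#C)[C@H](B2OC(C)(C)C(C)(C)O2)[C@H]1C(=C)CO[Si](C)(C)C(C)(C)C
F11 | step 13 | C-8 epimer of 19 (C-8 OH α, equatorial) | C=C[C@]1(CO[Si](C)(C)C(C)(C)C)C[C@H](O)[C@@H](C#C)[C@H](B2OC(C)(C)C(C)(C)O2)[C@H]1C(=C)CO[Si](C)(C)C(C)(C)C
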